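Ring A (C1–C6) is read as a masked 2-methylcyclohex-2-enone: C2 is the ketone, C3 carries the methyl, the C3–C4 epoxide stores the enone double bond and C6 bears the only carbon branch (C7). Cutting C1–C6 and C3=C4 gives a β-keto ester (C1–C3 plus the methyl) and a four-carbon enal ester (C4–C7), both bought. One amine-catalysed Michael addition/aldol condensation joins them, closes ring A and sets C6, from which every later centre is derived by substrate or reagent control. C7 arrives as an ester and is grown into the spiro-epoxide enone chain; the C1 ester and the ring epoxide are added to the enone afterwards.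

Key step: step 1

Remarks on the chemistry:
- Atom labels: ring C1 (CH–O-acyl), C2 (C=O), C3 (C–CH3), C4 (epoxide CH), C5 (CH2), C6 (CH); chain C7 (spiro-epoxide carbon), C14 (its CH2), C8 (C=O), C9=C10, C11 (carbinol). In these labels the target is 1S,3S,4S,6R,7R.
- Assumption: the (S)-configured prolinol silyl ether is taken to give 6R, by addition to the iminium face remote from its diphenyl(silyloxy)methyl group.
- Catalysts and unnumbered reagents, including (tributylstannyl)methanol, are bought.

Step 1
Reactants: 1 tert-butyl 3-oxopentanoate; 2 ethyl (E)-4-oxobut-2-enoate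
Product: 4 2-tert-butyl 1-ethyl (1R,2S)-4-methyl-3-oxocyclohex-4-ene-1,2-dicarboxylate, via Michael adduct 3 (not isolated)
Conditions: (S)-α,α-diphenylprolinol trimethylsilyl ether (10 mol%), PhCO2H (10 mol%), toluene, 0 °C to rt; then p-TsOH·H2O (20 mol%), 40 °C
Reagents that add atoms: none
Why: The amine condenses with the aldehyde of 2 to an E-configured iminium ion, the enol of 1 adds to the carbon β to the iminium carbon (the one bearing the ester) to form C1–C6, and after hydrolysis to 3 the acid makes the ethyl ketone enolise toward C3 and condense with the free aldehyde C4, water being lost to give C3=C4. The closest known reaction type is the diarylprolinol silyl ether-catalysed Michael addition of β-keto esters to enals followed by acid-mediated aldol condensation to cyclohexenones. Ring A closes by a 6-(enolendo)-exo-trig aldol addition. C6 is controlled by the catalyst alone, whose diphenyl(silyloxy)methyl group blocks one face of the iminium ion so that the (S)-amine gives 6R, whereas C1, flanked by two carbonyl groups, equilibrates to the trans diester and is removed in step 2. The step needs regioselectivity for the carbon α to the ester, secured because only the aldehyde is activated as an iminium ion, and it needs ring closure from C3, secured because attack from C1 would give a four-membered ring. The tert-butyl ester should survive at 40 °C, and material that has lost it early converges on 6 in step 2.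

Step 2
Reactants: 4 2-tert-butyl 1-ethyl (1R,2S)-4-methyl-3-oxocyclohex-4-ene-1,2-dicarboxylate
Product: 6 ethyl (1R)-4-methyl-5-oxocyclohex-3-ene-1-carboxylate, via β-keto acid 5 (not isolated)
Conditions: p-TsOH·H2O (0.2 equiv), toluene, 90 °C
Reagents that add atoms: none
Why: Acid-catalysed loss of 2-methylpropene from the tert-butyl ester and thermal decarboxylation of the resulting β-keto acid (ketonic cleavage of a β-keto ester) remove the C1 carboxyl, while the ethyl ester and C6, which is not α to the ketone, are unaffected.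

Step 3
Reactants: 6 ethyl (1R)-4-methyl-5-oxocyclohex-3-ene-1-carboxylate
Product: 7 ethyl (7R)-10-methyl-1,4-dioxaspiro[4.5]dec-9-ene-7-carboxylate
Conditions: (Me3SiOCH2)2, Me3SiOTf (5 mol%), CH2Cl2, −78 to −20 °C
Reagents that add atoms: 1,2-bis(trimethylsilyloxy)ethane, C[Si](C)(C)OCCO[Si](C)(C)C
Why: Acetalisation of the enone carbonyl with the bis-silyl ether of ethylene glycol under Me3SiOTf catalysis proceeds at low temperature without migration of the C3=C4 double bond or enolisation at C6 and masks the ketone against the organomagnesium reagents of step 4.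

Step 4
Reactants: 7 ethyl (7R)-10-methyl-1,4-dioxaspiro[4.5]dec-9-ene-7-carboxylate
Product: 9 1-[(7R)-10-methyl-1,4-dioxaspiro[4.5]dec-9-en-7-yl]ethan-1-one, via Weinreb amide 8 (not isolated)
Conditions: MeNH(OMe)·HCl, i-PrMgCl, THF, −20 °C; then MeMgBr, 0 °C; aq. NH4Cl
Reagents that add atoms: methylmagnesium bromide, C[Mg]Br
Why: Weinreb ketone synthesis in one pot: the amide MeN(OMe)MgCl made in the flask converts the ethyl ester into the N-methoxy-N-methylamide, and MeMgBr adds once to give a chelated tetrahedral adduct that releases the methyl ketone only on work-up, so over-addition and base-mediated epimerisation at C6 are avoided.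

Step 5
Reactants: 9 1-[(7R)-10-methyl-1,4-dioxaspiro[4.5]dec-9-en-7-yl]ethan-1-one
Product: 11 1-[(7R)-10-methyl-1,4-dioxaspiro[4.5]dec-9-en-7-yl]ethenyl trifluoromethanesulfonate, via potassium enolate 10 (not isolated)
Conditions: KN(SiMe3)2, THF, −78 °C; then PhNTf2, −78 to 0 °C
Reagents that add atoms: N-phenylbis(trifluoromethanesulfonimide), O=S(=O)(N(c1ccccc1)S(=O)(=O)C(F)(F)F)C(F)(F)F
Why: Kinetic enol triflate formation: the hindered amide base removes a proton from the methyl group and not from the C6 methine at −78 °C, and O-sulfonylation of the terminal enolate by PhNTf2 gives the 1,1-disubstituted enol triflate that stores C7=C14 and the later C7–C8 bond.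

Step 6
Reactants: 11 1-[(7R)-10-methyl-1,4-dioxaspiro[4.5]dec-9-en-7-yl]ethenyl trifluoromethanesulfonate
Product: 12 1-[(1R)-4-methyl-5-oxocyclohex-3-en-1-yl]ethenyl trifluoromethanesulfonate
Conditions: 1 M HCl, THF, rt
Reagents that add atoms: water, O
Why: Acid-catalysed acetal hydrolysis of the allylic dioxolane returns the conjugated enone, while the enol triflate is inert to dilute aqueous acid and C6 is not enolisable toward the ring ketone.

Step 7
Reactants: 12 1-[(1R)-4-methyl-5-oxocyclohex-3-en-1-yl]ethenyl trifluoromethanesulfonate; 13 isovaleric acid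
Product: 14 (1S,6R)-3-methyl-2-oxo-6-[1-(trifluoromethanesulfonyloxy)ethenyl]cyclohex-3-en-1-yl 3-methylbutanoate
Conditions: Mn(OAc)3·2H2O (3 equiv), 13 (10 equiv), benzene, reflux, azeotropic removal of AcOH/H2O
Reagents that add atoms: none
Why: α'-Acyloxylation of an enone with a trivalent manganese carboxylate: the enolate formed toward C1 is oxidised to the α-oxo radical, which takes up a 3-methylbutanoate ligand on the face away from the C6 substituent, and because C1 stays enolisable the product settles as the trans, diequatorial isomer; pre-exchange of Mn(OAc)3 with excess 13 and azeotropic removal of acetic acid suppress acetate transfer.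

Step 8
Reactants: 14 (1S,6R)-3-methyl-2-oxo-6-[1-(trifluoromethanesulfonyloxy)ethenyl]cyclohex-3-en-1-yl 3-methylbutanoate
Product: 15 (1S,6S)-6-(3-hydroxyprop-1-en-2-yl)-3-methyl-2-oxocyclohex-3-en-1-yl 3-methylbutanoate
Conditions: Bu3SnCH2OH, Pd(PPh3)4 (5 mol%), LiCl, 1,4-dioxane, 90 °C
Reagents that add atoms: (tributylstannyl)methanol, CCCC[Sn](CCCC)(CCCC)CO
Why: Stille coupling: oxidative addition of the enol triflate to zerovalent palladium, chloride-assisted transfer of the hydroxymethyl group from tin and reductive elimination form C7–C8 under neutral conditions that spare the α-acyloxy enone and give the free 2-substituted allylic alcohol directly.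

Step 9
Reactants: 15 (1S,6S)-6-(3-hydroxyprop-1-en-2-yl)-3-methyl-2-oxocyclohex-3-en-1-yl 3-methylbutanoate
Product: 16 (1S,6R)-6-[(2S)-2-(hydroxymethyl)oxiran-2-yl]-3-methyl-2-oxocyclohex-3-en-1-yl 3-methylbutanoate
Conditions: Ti(Oi-Pr)4 (10 mol%), L-(+)-diethyl tartrate (12 mol%), t-BuOOH (2 equiv), 4 Å MS, CH2Cl2, −20 °C
Reagents that add atoms: tert-butyl hydroperoxide, CC(C)(C)OO
Why: Sharpless asymmetric epoxidation: the Ti(Oi-Pr)4/L-(+)-tartrate catalyst binds the primary allylic alcohol and delivers the peroxide oxygen to one face of C7=C14 under reagent control, giving the (S)-2-substituted glycidol that becomes 7R once C8 is oxidised, while the electron-poor ring enone does not react.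

Step 10
Reactants: 16 (1S,6R)-6-[(2S)-2-(hydroxymethyl)oxiran-2-yl]-3-methyl-2-oxocyclohex-3-en-1-yl 3-methylbutanoate
Product: 17 (1S,2S,6R)-2-hydroxy-6-[(2S)-2-(hydroxymethyl)oxiran-2-yl]-3-methylcyclohex-3-en-1-yl 3-methylbutanoate
Conditions: NaBH4, CeCl3·7H2O, MeOH, −78 °C; AcOH quench
Reagents that add atoms: none
Why: Luche reduction: the CeCl3-modified borohydride reduces the enone carbonyl 1,2 and attacks axially on the face opposite the equatorial C6 substituent, so the new C2 hydroxyl is pseudo-equatorial, cis to the C6 side chain and trans to the C1 ester, and the low temperature with an acidic quench keeps the ester from shifting to the new hydroxyl.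

Step 11
Reactants: 17 (1S,2S,6R)-2-hydroxy-6-[(2S)-2-(hydroxymethyl)oxiran-2-yl]-3-methylcyclohex-3-en-1-yl 3-methylbutanoate
Product: 18 (1R,2R,3S,4R,6S)-2-hydroxy-4-[(2S)-2-(hydroxymethyl)oxiran-2-yl]-1-methyl-7-oxabicyclo[4.1.0]heptan-3-yl 3-methylbutanoate
Conditions: VO(acac)2 (5 mol%), t-BuOOH, CH2Cl2, 0 °C to rt
Reagents that add atoms: tert-butyl hydroperoxide, CC(C)(C)OO
Why: Hydroxyl-directed epoxidation: the C2 alkoxide bound to the pentavalent vanadium tert-butyl peroxide formed from VO(acac)2 delivers oxygen to the same face of the trisubstituted C3=C4 bond, so the ring epoxide is syn to the C2 hydroxyl, that is cis to the C6 side chain and trans to the C1 ester, fixing C3 and C4.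

Step 12
Reactants: 18 (1R,2R,3S,4R,6S)-2-hydroxy-4-[(2S)-2-(hydroxymethyl)oxiran-2-yl]-1-methyl-7-oxabicyclo[4.1.0]heptan-3-yl 3-methylbutanoate
Product: 19 (1R,2R,3S,4R,6S)-4-[(2R)-2-formyloxiran-2-yl]-2-hydroxy-1-methyl-7-oxabicyclo[4.1.0]heptan-3-yl 3-methylbutanoate
Conditions: TEMPO (10 mol%), PhI(OAc)2, CH2Cl2, rt
Reagents that add atoms: none
Why: Oxoammonium (TEMPO) oxidation is selective for the primary over the hindered secondary C2 alcohol and stops at the aldehyde, which cannot epimerise because C7 is quaternary, and the bulky C7 group keeps C6 equatorial so that the bridged lactol required for over-oxidation cannot form.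

Step 13
Reactants: 20 2-methylbut-3-yn-2-ol
Product: 22 (E)-4-iodo-2-methylbut-3-en-2-ol, via vinylstannane 21 (not isolated)
Conditions: Bu3SnH, Pd(PPh3)2Cl2 (2 mol%), THF, 0 °C to rt; then I2, 0 °C
Reagents that add atoms: iodine, [I][I]
Why: Palladium-catalysed syn hydrostannylation places tin on the terminal carbon away from the tertiary carbinol to give the (E)-alkenylstannane, and iododestannylation with I2 proceeds with retention of the double-bond geometry.

Step 14
Reactants: 19 (1R,2R,3S,4R,6S)-4-[(2R)-2-formyloxiran-2-yl]-2-hydroxy-1-methyl-7-oxabicyclo[4.1.0]heptan-3-yl 3-methylbutanoate; 22 (E)-4-iodo-2-methylbut-3-en-2-ol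
Product: 23 (1R,2R,3S,4R,6S)-4-{(2R)-2-[(2E)-1,4-dihydroxy-4-methylpent-2-en-1-yl]oxiran-2-yl}-2-hydroxy-1-methyl-7-oxabicyclo[4.1.0]heptan-3-yl 3-methylbutanoate (both C8 epimers)
Conditions: CrCl2 (6 equiv), NiCl2 (2 mol%), DMSO, rt
Reagents that add atoms: none
Why: Nozaki–Hiyama–Kishi coupling: zerovalent nickel generated from NiCl2 inserts into the C–I bond, transmetalation gives an alkenyl–CrCl2 species of trivalent chromium that adds only to the aldehyde with retention of the E geometry and tolerates the ester, both epoxides and the free hydroxyl groups, and the C8 configuration is irrelevant because it is removed in step 15.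

Step 15
Reactants: 23 (1R,2R,3S,4R,6S)-4-{(2R)-2-[(2E)-1,4-dihydroxy-4-methylpent-2-en-1-yl]oxiran-2-yl}-2-hydroxy-1-methyl-7-oxabicyclo[4.1.0]heptan-3-yl 3-methylbutanoate
Product: 24 (1S,3S,4R,6S)-4-{(2R)-2-[(2E)-4-hydroxy-4-methylpent-2-enoyl]oxiran-2-yl}-1-methyl-2-oxo-7-oxabicyclo[4.1.0]heptan-3-yl 3-methylbutanoate (CNP0292003.1)
Conditions: Dess–Martin periodinane (3 equiv), pyridine, CH2Cl2, 0 °C to rt
Reagents that add atoms: none
Why: Dess–Martin oxidation converts the C2 and the allylic C8 secondary alcohols into ketones under buffered, near-neutral conditions that leave the tertiary C11 alcohol, both epoxides and the enolisable C1 centre untouched, and creates no stereocentre.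

Compound list
1 | tert-butyl 3-oxopentanoate | CCC(=O)CC(=O)OC(C)(C)C | starting material
2 | ethyl (E)-4-oxobut-2-enoate | CCOC(=O)/C=C/C=O | starting material
3 | Michael adduct (not isolated): 1-tert-butyl 4-ethyl (3R)-3-(2-oxoethyl)-2-propanoylbutanedioate, C2 epimers | CCC(=O)C(C(=O)OC(C)(C)C)[C@@H](CC=O)C(=O)OCC | intermediate
4 | 2-tert-butyl 1-ethyl (1R,2S)-4-methyl-3-oxocyclohex-4-ene-1,2-dicarboxylate (trans) | CC(C)(C)OC(=O)[C@@H]1C(=O)C(C)=CC[C@H]1C(=O)OCC | intermediate
5 | β-keto acid (not isolated): (1S,6R)-6-(ethoxycarbonyl)-3-methyl-2-oxocyclohex-3-ene-1-carboxylic acid | OC(=O)[C@@H]1C(=O)C(C)=CC[C@H]1C(=O)OCC | intermediate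
6 | ethyl (1R)-4-methyl-5-oxocyclohex-3-ene-1-carboxylate | CCOC(=O)[C@@H]1CC=C(C)C(=O)C1 | intermediate
7 | ethyl (7R)-10-methyl-1,4-dioxaspiro[4.5]dec-9-ene-7-carboxylate | CCOC(=O)[C@@H]1CC=C(C)C2(OCCO2)C1 | intermediate
8 | Weinreb amide (not isolated): (7R)-N-methoxy-N,10-dimethyl-1,4-dioxaspiro[4.5]dec-9-ene-7-carboxamide | CON(C)C(=O)[C@@H]1CC=C(C)C2(OCCO2)C1 | intermediate
9 | 1-[(7R)-10-methyl-1,4-dioxaspiro[4.5]dec-9-en-7-yl]ethan-1-one | CC(=O)[C@@H]1CC=C(C)C2(OCCO2)C1 | intermediate
10 | potassium enolate (not isolated): potassium 1-[(7R)-10-methyl-1,4-dioxaspiro[4.5]dec-9-en-7-yl]ethen-1-olate | [K+].[O-]C(=C)[C@@H]1CC=C(C)C2(OCCO2)C1 | intermediate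
11 | 1-[(7R)-10-methyl-1,4-dioxaspiro[4.5]dec-9-en-7-yl]ethenyl trifluoromethanesulfonate | C=C(OS(=O)(=O)C(F)(F)F)[C@@H]1CC=C(C)C2(OCCO2)C1 | intermediate
12 | 1-[(1R)-4-methyl-5-oxocyclohex-3-en-1-yl]ethenyl trifluoromethanesulfonate | C=C(OS(=O)(=O)C(F)(F)F)[C@@H]1CC=C(C)C(=O)C1 | intermediate
13 | isovaleric acid (3-methylbutanoic acid) | CC(C)CC(=O)O | starting material
14 | (1S,6R)-3-methyl-2-oxo-6-[1-(trifluoromethanesulfonyloxy)ethenyl]cyclohex-3-en-1-yl 3-methylbutanoate (ester trans to the C6 group) | CC(C)CC(=O)O[C@@H]1C(=O)C(C)=CC[C@H]1C(=C)OS(=O)(=O)C(F)(F)F | intermediate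
15 | (1S,6S)-6-(3-hydroxyprop-1-en-2-yl)-3-methyl-2-oxocyclohex-3-en-1-yl 3-methylbutanoate | CC(C)CC(=O)O[C@@H]1C(=O)C(C)=CC[C@H]1C(=C)CO | intermediate
16 | (1S,6R)-6-[(2S)-2-(hydroxymethyl)oxiran-2-yl]-3-methyl-2-oxocyclohex-3-en-1-yl 3-methylbutanoate | CC(C)CC(=O)O[C@@H]1C(=O)C(C)=CC[C@H]1[C@]1(CO)CO1 | intermediate
17 | (1S,2S,6R)-2-hydroxy-6-[(2S)-2-(hydroxymethyl)oxiran-2-yl]-3-methylcyclohex-3-en-1-yl 3-methylbutanoate (C2 hydroxyl cis to the C6 chain) | CC(C)CC(=O)O[C@@H]1[C@@H](O)C(C)=CC[C@H]1[C@]1(CO)CO1 | intermediate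
18 | (1R,2R,3S,4R,6S)-2-hydroxy-4-[(2S)-2-(hydroxymethyl)oxiran-2-yl]-1-methyl-7-oxabicyclo[4.1.0]heptan-3-yl 3-methylbutanoate (ring epoxide syn to the C2 hydroxyl) | CC(C)CC(=O)O[C@@H]1[C@@H](O)[C@@]2(C)O[C@H]2C[C@H]1[C@]1(CO)CO1 | intermediate
19 | (1R,2R,3S,4R,6S)-4-[(2R)-2-formyloxiran-2-yl]-2-hydroxy-1-methyl-7-oxabicyclo[4.1.0]heptan-3-yl 3-methylbutanoate | CC(C)CC(=O)O[C@@H]1[C@@H](O)[C@@]2(C)O[C@H]2C[C@H]1[C@]1(C=O)CO1 | intermediate
20 | 2-methylbut-3-yn-2-ol | CC(C)(O)C#C | starting material
21 | vinylstannane (not isolated): (E)-2-methyl-4-(tributylstannyl)but-3-en-2-ol | CCCC[Sn](CCCC)(CCCC)/C=C/C(C)(C)O | intermediate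
22 | (E)-4-iodo-2-methylbut-3-en-2-ol | CC(C)(O)/C=C/I | intermediate
23 | (1R,2R,3S,4R,6S)-4-{(2R)-2-[(2E)-1,4-dihydroxy-4-methylpent-2-en-1-yl]oxiran-2-yl}-2-hydroxy-1-methyl-7-oxabicyclo[4.1.0]heptan-3-yl 3-methylbutanoate, both C8 epimers | CC(C)CC(=O)O[C@@H]1[C@@H](O)[C@@]2(C)O[C@H]2C[C@H]1[C@]1(C(O)/C=C/C(C)(C)O)CO1 | intermediate
24 | (1S,3S,4R,6S)-4-{(2R)-2-[(2E)-4-hydroxy-4-methylpent-2-enoyl]oxiran-2-yl}-1-methyl-2-oxo-7-oxabicyclo[4.1.0]heptan-3-yl 3-methylbutanoate | CC(C)CC(=O)O[C@@H]1C(=O)[C@@]2(C)O[C@H]2C[C@H]1[C@]1(C(=O)/C=C/C(C)(C)O)CO1 | target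

Total step count: 15 (14 in the main line plus step 13 for the alkenyl iodide).
Longest linear sequence: 14 steps (steps 1–12, 14 and 15, from 1 and 2 to 24).

Steps most likely to fail

Step 7. The manganese-mediated acyloxylation may stall or transfer acetate in competition with 3-methylbutanoate. It may also lose face selectivity at C1, and the enol triflate may be degraded by prolonged heating with carboxylic acid. The fallback sets out from 12 and comes back at 14. Soft enolisation of 12 with Me3SiOTf and Et3N gives the cross-conjugated silyl dienol ether F1. Rubottom oxidation with dimethyldioxirane at −78 °C, which attacks the face away from the C6 substituent, followed by desilylation gives the trans α'-hydroxy enone F2. Esterification of F2 with 13 (DCC, DMAP, CH2Cl2) returns 14.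

Step 8. Transfer of the sp3 hydroxymethyl group from tin may be slow. Protodetriflation or thermal decomposition of the α-acyloxy enone would then compete with coupling. The fallback sets out from 14 and comes back at 15. Reductive carbonylation of the triflate (Pd(PPh3)4, LiCl, CO at 1 atm, slow addition of Bu3SnH, THF, 50 °C) gives the 2-substituted acrolein F3. NaBH(OAc)3 then reduces the aldehyde selectively in the presence of the ring ketone and the ester to give 15.

Step 14. The divalent chromium may open or reduce the α,β-epoxy aldehyde. Alternatively the hindered aldehyde may add so slowly that the alkenyl metal species is protonated instead. The fallback sets out from 19 and 20 and comes back at 23. Silylation of 20 (Et3SiCl, imidazole) gives the triethylsilyl ether F4. Hydrozirconation with Cp2Zr(H)Cl gives the alkenylzirconium complex F5, and transmetalation with Me2Zn gives the alkenyl(methyl)zinc F6. F6 adds to the aldehyde of 19 without touching the ester or the epoxides and gives the silyl ether F7. HF·pyridine in THF at 0 °C removes the silyl group and returns 23.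

Further compounds
F1 | step 7 | 1-[(1R)-4-methyl-3-(trimethylsilyloxy)cyclohexa-2,4-dien-1-yl]ethenyl trifluoromethanesulfonate | C=C(OS(=O)(=O)C(F)(F)F)[C@@H]1CC=C(C)C(O[Si](C)(C)C)=C1
F2 | step 7 | 1-[(1R,6S)-6-hydroxy-4-methyl-5-oxocyclohex-3-en-1-yl]ethenyl trifluoromethanesulfonate | O[C@@H]1C(=O)C(C)=CC[C@H]1C(=C)OS(=O)(=O)C(F)(F)F
F3 | step 8 | (1S,6S)-3-methyl-2-oxo-6-(3-oxoprop-1-en-2-yl)cyclohex-3-en-1-yl 3-methylbutanoate | CC(C)CC(=O)O[C@@H]1C(=O)C(C)=CC[C@H]1C(=C)C=O
F4 | step 14 | triethyl[(2-methylbut-3-yn-2-yl)oxy]silane | CC[Si](CC)(CC)OC(C)(C)C#C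
F5 | step 14 | chlorobis(cyclopentadienyl)[(E)-3-methyl-3-(triethylsilyloxy)but-1-en-1-yl]zirconium | CC[Si](CC)(CC)OC(C)(C)/C=C/[Zr](Cl)(C1C=CC=C1)C1C=CC=C1
F6 | step 14 | methyl[(E)-3-methyl-3-(triethylsilyloxy)but-1-en-1-yl]zinc | CC[Si](CC)(CC)OC(C)(C)/C=C/[Zn]C
F7 | step 14 | C11 triethylsilyl ether of 23, both C8 epimers | CC(C)CC(=O)O[C@@H]1[C@@H](O)[C@@]2(C)O[C@H]2C[C@H]1[C@]1(C(O)/C=C/C(C)(C)O[Si](CC)(CC)CC)CO1
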